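Atoms are numbered from the lactone carbonyl (C1) to the terminal methyl (C20). The route rests on cutting C11–C12, between carbinol carbon C11 and the first CH2 of the nonyl chain. The key step exploits that C11 is the only oxygenated carbon bonded to a plain alkyl chain (C12–C20), and that the dihydropyranone ring (ring O, C1–C5) is inert to alkylzinc: in one operation a chiral bis(sulfonamide)/Ti(OiPr)4 catalyst should transfer nonyl from dinonylzinc to aldehyde carbon C11, setting the last stereocentre. The precursor is the complete C1–C11 lactone aldehyde with C7/C9 held as an acetonide, built from propane-1,3-diol by iridium-catalysed allylations.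

Key step: step 8

Assumption: the facial sense of each chiral catalyst is assigned from its usual behaviour with unbranched aliphatic substrates, and the ligand antipode is used should the opposite face be delivered; nonylmagnesium bromide solution and both ligand antipodes are taken as commercial.

Step 1
Reactants: 1 propane-1,3-diol; 2 allyl acetate
Product: 4 (4R,6R)-nona-1,8-diene-4,6-diol, via (3R)-hex-5-ene-1,3-diol 3 (not isolated)
Conditions: [Ir(cod)Cl]2 (5 mol %), (R)-Cl,MeO-BIPHEP (10 mol %), 4-chloro-3-nitrobenzoic acid (20 mol %), Cs2CO3 (40 mol %), 2 (10 equiv), 1,4-dioxane, 90 °C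
Reagents that add atoms: allyl acetate, C=CCOC(C)=O
Why: Iridium-catalysed transfer-hydrogenative carbonyl allylation from the alcohol oxidation level (Krische allylation) dehydrogenates each CH2OH in situ and allylates the transient aldehyde with a chiral π-allyl iridium C,O-benzoate, so both stereocentres (C7 and C9, both R here) are set by the catalyst and the C2-symmetric anti diol should result.

Step 2
Reactants: 4 (4R,6R)-nona-1,8-diene-4,6-diol; 5 2,2-dimethoxypropane
Product: 6 (4R,6R)-2,2-dimethyl-4,6-di(prop-2-en-1-yl)-1,3-dioxane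
Conditions: 5 (3 equiv), PPTS (5 mol %), CH2Cl2, rt
Reagents that add atoms: 2,2-dimethoxypropane, COC(C)(C)OC
Why: Acid-catalysed transacetalisation ties the anti 1,3-diol into an acetonide without touching either stereocentre.

Step 3
Reactants: 6 (4R,6R)-2,2-dimethyl-4,6-di(prop-2-en-1-yl)-1,3-dioxane
Product: 8 2,2'-[(4R,6R)-2,2-dimethyl-1,3-dioxane-4,6-diyl]di(ethan-1-ol), via bis-ozonide 7 (not isolated)
Conditions: O3, CH2Cl2, −78 °C; then NaBH4 (6 equiv), MeOH, −78 °C to rt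
Reagents that add atoms: ozone, [O-][O+]=O
Why: Ozonolysis of both terminal alkenes gives the bis-ozonide, which NaBH4 reduces directly to the two primary alcohols, leaving the acetonide and both stereocentres untouched.

Step 4
Reactants: 8 2,2'-[(4R,6R)-2,2-dimethyl-1,3-dioxane-4,6-diyl]di(ethan-1-ol); 2 allyl acetate
Product: 9 (2S)-1-[(4R,6R)-6-(2-hydroxyethyl)-2,2-dimethyl-1,3-dioxan-4-yl]pent-4-en-2-ol
Conditions: 8 (2 equiv), 2 (1 equiv), [Ir(cod)Cl]2 (2.5 mol %), (S)-Cl,MeO-BIPHEP (5 mol %), 4-chloro-3-nitrobenzoic acid (10 mol %), Cs2CO3 (20 mol %), 1,4-dioxane, 90 °C; unreacted 8 recovered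
Reagents that add atoms: allyl acetate, C=CCOC(C)=O
Why: The same Krische allylation with the antipodal ligand and limiting allyl acetate should allylate one of the two homotopic CH2OH termini of C2-symmetric 8, the catalyst setting C5 (S, anti to C7); the mono-adduct is separated from recovered 8 and the bis-adduct.

Step 5
Reactants: 9 (2S)-1-[(4R,6R)-6-(2-hydroxyethyl)-2,2-dimethyl-1,3-dioxan-4-yl]pent-4-en-2-ol
Product: 10 2-[(4S,6R)-6-[(2S)-2-hydroxypent-4-en-1-yl]-2,2-dimethyl-1,3-dioxan-4-yl]acetaldehyde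
Conditions: TEMPO (10 mol %), PhI(OAc)2 (1.1 equiv), CH2Cl2, rt
Reagents that add atoms: none
Why: Oxoammonium (TEMPO) oxidation is selective for the primary over the secondary homoallylic alcohol and stops at the aldehyde.

Step 6
Reactants: 10 2-[(4S,6R)-6-[(2S)-2-hydroxypent-4-en-1-yl]-2,2-dimethyl-1,3-dioxan-4-yl]acetaldehyde; 11 acryloyl chloride
Product: 12 (2S)-1-[(4S,6S)-2,2-dimethyl-6-(2-oxoethyl)-1,3-dioxan-4-yl]pent-4-en-2-yl prop-2-enoate
Conditions: 11 (1.5 equiv), iPr2NEt (2.5 equiv), CH2Cl2, −78 to −20 °C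
Reagents that add atoms: acryloyl chloride, C=CC(=O)Cl
Why: O-acylation of the only free hydroxyl with an acid chloride proceeds with retention at C5, and the hindered amine at low temperature should spare the β-alkoxy aldehyde.

Step 7
Reactants: 12 (2S)-1-[(4S,6S)-2,2-dimethyl-6-(2-oxoethyl)-1,3-dioxan-4-yl]pent-4-en-2-yl prop-2-enoate
Product: 13 2-[(4S,6S)-2,2-dimethyl-6-{[(2S)-6-oxo-3,6-dihydro-2H-pyran-2-yl]methyl}-1,3-dioxan-4-yl]acetaldehyde
Conditions: second-generation Grubbs catalyst RuCl2(=CHPh)(H2IMes)(PCy3) (5 mol %), CH2Cl2 (5 mM), 40 °C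
Reagents that add atoms: none
Why: Ring-closing metathesis of the acrylate onto the homoallylic alkene closes the six-membered α,β-unsaturated lactone with loss of ethylene, and ruthenium carbenes tolerate aldehydes.

Step 8
Reactants: 13 2-[(4S,6S)-2,2-dimethyl-6-{[(2S)-6-oxo-3,6-dihydro-2H-pyran-2-yl]methyl}-1,3-dioxan-4-yl]acetaldehyde; 14 nonylmagnesium bromide
Product: 16 (6S)-6-{[(4S,6R)-6-[(2S)-2-hydroxyundecyl]-2,2-dimethyl-1,3-dioxan-4-yl]methyl}-5,6-dihydro-2H-pyran-2-one, via dinonylzinc 15 (not isolated)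
Conditions: 14 (5 equiv), ZnCl2 (2.5 equiv), Et2O, 0 °C to rt, then 1,4-dioxane, filtration; Ti(OiPr)4 (1.5 equiv), (1R,2R)-N,N'-bis(trifluoromethylsulfonyl)cyclohexane-1,2-diamine (10 mol %), toluene, −20 °C; 13, −20 °C; aq. NH4Cl
Reagents that add atoms: nonylmagnesium bromide, CCCCCCCCC[Mg]Br
Why: Transmetallation of 14 with ZnCl2 gives salt-free 15, which passes a nonyl group to titanium; the chiral titanium bis(sulfonamide) complex binds the aldehyde as a Lewis acid and delivers nonyl to one face of C11, forming the C11–C12 bond. The closest known reaction type is the catalytic enantioselective addition of dialkylzincs to aldehydes with Ti(OiPr)4 and the trans-cyclohexane-1,2-diamine bis(triflamide) ligand, which accepts unbranched and β-oxygenated aliphatic aldehydes. No ring is closed. The new C11 stereocentre (S) is set by the catalyst, the (1R,2R) ligand directing attack to the Si face, while the C9 oxygen is locked in the dioxane and should exert little substrate bias. The step needs chemoselectivity for the aldehyde over the conjugated lactone, secured by the low reactivity of alkylzinc and alkyltitanium species toward esters and enoates, and it needs facial selectivity, which rests on catalyst control.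

Step 9
Reactants: 16 (6S)-6-{[(4S,6R)-6-[(2S)-2-hydroxyundecyl]-2,2-dimethyl-1,3-dioxan-4-yl]methyl}-5,6-dihydro-2H-pyran-2-one
Product: 17 (6S)-6-[(2S,4R,6S)-2,4,6-trihydroxypentadecyl]-5,6-dihydro-2H-pyran-2-one
Conditions: AcOH/H2O (4:1), 40 °C
Reagents that add atoms: none
Why: Mild acid hydrolysis of the anti (twist-boat) acetonide frees the C7 and C9 hydroxyls, while the lactone survives aqueous acetic acid and the 5,7-anti arrangement disfavours intramolecular oxa-Michael closure.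

Compound list
1 | propane-1,3-diol | OCCCO | starting material
2 | allyl acetate | C=CCOC(C)=O | starting material
3 | (3R)-hex-5-ene-1,3-diol | OCC[C@H](O)CC=C | intermediate
4 | (4R,6R)-nona-1,8-diene-4,6-diol | C=CC[C@@H](O)C[C@H](O)CC=C | intermediate
5 | 2,2-dimethoxypropane | COC(C)(C)OC | starting material
6 | (4R,6R)-2,2-dimethyl-4,6-di(prop-2-en-1-yl)-1,3-dioxane | C=CC[C@@H]1C[C@@H](CC=C)OC(C)(C)O1 | intermediate
7 | bis-ozonide, (4S,6S)-2,2-dimethyl-4,6-bis[(1,2,4-trioxolan-3-yl)methyl]-1,3-dioxane (trioxolane carbons as a mixture) | C1(OCOO1)C[C@@H]2C[C@@H](CC3OCOO3)OC(C)(C)O2 | intermediate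
8 | 2,2'-[(4R,6R)-2,2-dimethyl-1,3-dioxane-4,6-diyl]di(ethan-1-ol) | OCC[C@@H]1C[C@@H](CCO)OC(C)(C)O1 | intermediate
9 | (2S)-1-[(4R,6R)-6-(2-hydroxyethyl)-2,2-dimethyl-1,3-dioxan-4-yl]pent-4-en-2-ol | OCC[C@@H]1C[C@@H](C[C@@H](O)CC=C)OC(C)(C)O1 | intermediate
10 | 2-[(4S,6R)-6-[(2S)-2-hydroxypent-4-en-1-yl]-2,2-dimethyl-1,3-dioxan-4-yl]acetaldehyde | O=CC[C@@H]1C[C@@H](C[C@@H](O)CC=C)OC(C)(C)O1 | intermediate
11 | acryloyl chloride | C=CC(=O)Cl | starting material
12 | (2S)-1-[(4S,6S)-2,2-dimethyl-6-(2-oxoethyl)-1,3-dioxan-4-yl]pent-4-en-2-yl prop-2-enoate | O=CC[C@@H]1C[C@@H](C[C@@H](OC(=O)C=C)CC=C)OC(C)(C)O1 | intermediate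
13 | 2-[(4S,6S)-2,2-dimethyl-6-{[(2S)-6-oxo-3,6-dihydro-2H-pyran-2-yl]methyl}-1,3-dioxan-4-yl]acetaldehyde | O=CC[C@@H]1C[C@@H](C[C@@H]2CC=CC(=O)O2)OC(C)(C)O1 | intermediate
14 | nonylmagnesium bromide | CCCCCCCCC[Mg]Br | starting material
15 | dinonylzinc | CCCCCCCCC[Zn]CCCCCCCCC | intermediate
16 | (6S)-6-{[(4S,6R)-6-[(2S)-2-hydroxyundecyl]-2,2-dimethyl-1,3-dioxan-4-yl]methyl}-5,6-dihydro-2H-pyran-2-one | CCCCCCCCC[C@H](O)C[C@@H]1C[C@@H](C[C@@H]2CC=CC(=O)O2)OC(C)(C)O1 | intermediate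
17 | (6S)-6-[(2S,4R,6S)-2,4,6-trihydroxypentadecyl]-5,6-dihydro-2H-pyran-2-one | CCCCCCCCC[C@H](O)C[C@@H](O)C[C@H](O)C[C@@H]1CC=CC(=O)O1 | target

Total step count: 9. Longest linear sequence: 9 steps (1 to 17).

Steps most likely to fail

Step 8 (key step). Facial discrimination at C11 may be eroded if the Lewis-acidic titanium is also held by the β-oxygen of the dioxane (catalyst–substrate mismatch), and the unbranched aldehyde may enolise. The fallback sets out from 13 and comes back at 17; it sets the stereocentre after the C–C bond is made. Addition of 15 to 13 with Ti(OiPr)4 and the racemic ligand should give the C11-epimeric alcohols (6S)-6-{[(4S,6R)-6-(2-hydroxyundecyl)-2,2-dimethyl-1,3-dioxan-4-yl]methyl}-5,6-dihydro-2H-pyran-2-one F1. Dess–Martin oxidation should give the ketone (6S)-6-{[(4S,6S)-2,2-dimethyl-6-(2-oxoundecyl)-1,3-dioxan-4-yl]methyl}-5,6-dihydro-2H-pyran-2-one F2. AcOH/H2O should remove the acetonide to give the β,δ-dihydroxy ketone (6S)-6-[(2S,4S)-2,4-dihydroxy-6-oxopentadecyl]-5,6-dihydro-2H-pyran-2-one F3. Me4NBH(OAc)3 in MeCN/AcOH at −30 °C (Evans–Saksena reduction) then delivers hydride intramolecularly from the borate of the C9 hydroxyl and should give the 9,11-anti triol 17.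

Step 4. Over-allylation to the bis-adduct and stalling of catalyst turnover with limiting allyl acetate may make the statistical separation inefficient. The fallback sets out from 8 and comes back at 13. Monosilylation (NaH, TBSCl, THF) should give 2-[(4R,6R)-6-{2-[(tert-butyldimethylsilyl)oxy]ethyl}-2,2-dimethyl-1,3-dioxan-4-yl]ethan-1-ol F4. Krische allylation with excess 2 and the (S)-ligand should give (2S)-1-[(4R,6R)-6-{2-[(tert-butyldimethylsilyl)oxy]ethyl}-2,2-dimethyl-1,3-dioxan-4-yl]pent-4-en-2-ol F5. Acylation with 11 and iPr2NEt should give (2S)-1-[(4S,6R)-6-{2-[(tert-butyldimethylsilyl)oxy]ethyl}-2,2-dimethyl-1,3-dioxan-4-yl]pent-4-en-2-yl prop-2-enoate F6. Ring-closing metathesis should give (6S)-6-{[(4S,6R)-6-{2-[(tert-butyldimethylsilyl)oxy]ethyl}-2,2-dimethyl-1,3-dioxan-4-yl]methyl}-5,6-dihydro-2H-pyran-2-one F7. HF·pyridine should free the alcohol (6S)-6-{[(4S,6R)-6-(2-hydroxyethyl)-2,2-dimethyl-1,3-dioxan-4-yl]methyl}-5,6-dihydro-2H-pyran-2-one F8, and Dess–Martin oxidation returns to 13.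

Step 6. Base-induced β-elimination of the dioxane oxygen from the β-alkoxy aldehyde, or acylation of its enol, may compete with ester formation. The fallback sets out from 9 and comes back at 13; the aldehyde is unveiled only after the lactone is closed. Selective silylation of the primary hydroxyl (TESCl, imidazole, CH2Cl2, −20 °C) should give (2S)-1-[(4R,6R)-2,2-dimethyl-6-{2-[(triethylsilyl)oxy]ethyl}-1,3-dioxan-4-yl]pent-4-en-2-ol F9. Acylation with 11 should give (2S)-1-[(4S,6R)-2,2-dimethyl-6-{2-[(triethylsilyl)oxy]ethyl}-1,3-dioxan-4-yl]pent-4-en-2-yl prop-2-enoate F10. Ring-closing metathesis should give (6S)-6-{[(4S,6R)-2,2-dimethyl-6-{2-[(triethylsilyl)oxy]ethyl}-1,3-dioxan-4-yl]methyl}-5,6-dihydro-2H-pyran-2-one F11. Swern oxidation ((COCl)2, DMSO, Et3N) cleaves the primary triethylsilyl ether and oxidises it in the same flask to 13.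

Further compounds
F1 | step 8 | (6S)-6-{[(4S,6R)-6-(2-hydroxyundecyl)-2,2-dimethyl-1,3-dioxan-4-yl]methyl}-5,6-dihydro-2H-pyran-2-one, mixture of C11 epimers | CCCCCCCCCC(O)C[C@@H]1C[C@@H](C[C@@H]2CC=CC(=O)O2)OC(C)(C)O1
F2 | step 8 | (6S)-6-{[(4S,6S)-2,2-dimethyl-6-(2-oxoundecyl)-1,3-dioxan-4-yl]methyl}-5,6-dihydro-2H-pyran-2-one | CCCCCCCCCC(=O)C[C@@H]1C[C@@H](C[C@@H]2CC=CC(=O)O2)OC(C)(C)O1
F3 | step 8 | (6S)-6-[(2S,4S)-2,4-dihydroxy-6-oxopentadecyl]-5,6-dihydro-2H-pyran-2-one | CCCCCCCCCC(=O)C[C@@H](O)C[C@H](O)C[C@@H]1CC=CC(=O)O1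
F4 | step 4 | 2-[(4R,6R)-6-{2-[(tert-butyldimethylsilyl)oxy]ethyl}-2,2-dimethyl-1,3-dioxan-4-yl]ethan-1-ol | CC(C)(C)[Si](C)(C)OCC[C@@H]1C[C@@H](CCO)OC(C)(C)O1
F5 | step 4 | (2S)-1-[(4R,6R)-6-{2-[(tert-butyldimethylsilyl)oxy]ethyl}-2,2-dimethyl-1,3-dioxan-4-yl]pent-4-en-2-ol | CC(C)(C)[Si](C)(C)OCC[C@@H]1C[C@@H](C[C@@H](O)CC=C)OC(C)(C)O1
F6 | step 4 | (2S)-1-[(4S,6R)-6-{2-[(tert-butyldimethylsilyl)oxy]ethyl}-2,2-dimethyl-1,3-dioxan-4-yl]pent-4-en-2-yl prop-2-enoate | CC(C)(C)[Si](C)(C)OCC[C@@H]1C[C@@H](C[C@@H](OC(=O)C=C)CC=C)OC(C)(C)O1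
F7 | step 4 | (6S)-6-{[(4S,6R)-6-{2-[(tert-butyldimethylsilyl)oxy]ethyl}-2,2-dimethyl-1,3-dioxan-4-yl]methyl}-5,6-dihydro-2H-pyran-2-one | CC(C)(C)[Si](C)(C)OCC[C@@H]1C[C@@H](C[C@@H]2CC=CC(=O)O2)OC(C)(C)O1
F8 | step 4 | (6S)-6-{[(4S,6R)-6-(2-hydroxyethyl)-2,2-dimethyl-1,3-dioxan-4-yl]methyl}-5,6-dihydro-2H-pyran-2-one | OCC[C@@H]1C[C@@H](C[C@@H]2CC=CC(=O)O2)OC(C)(C)O1
F9 | step 6 | (2S)-1-[(4R,6R)-2,2-dimethyl-6-{2-[(triethylsilyl)oxy]ethyl}-1,3-dioxan-4-yl]pent-4-en-2-ol | CC[Si](CC)(CC)OCC[C@@H]1C[C@@H](C[C@@H](O)CC=C)OC(C)(C)O1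
F10 | step 6 | (2S)-1-[(4S,6R)-2,2-dimethyl-6-{2-[(triethylsilyl)oxy]ethyl}-1,3-dioxan-4-yl]pent-4-en-2-yl prop-2-enoate | CC[Si](CC)(CC)OCC[C@@H]1C[C@@H](C[C@@H](OC(=O)C=C)CC=C)OC(C)(C)O1
F11 | step 6 | (6S)-6-{[(4S,6R)-2,2-dimethyl-6-{2-[(triethylsilyl)oxy]ethyl}-1,3-dioxan-4-yl]methyl}-5,6-dihydro-2H-pyran-2-one | CC[Si](CC)(CC)OCC[C@@H]1C[C@@H](C[C@@H]2CC=CC(=O)O2)OC(C)(C)O1
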